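The target is a passing stock, made from the starting material and lost again, so it peaks where making equals loss.

| flask | starting material | partner | remark | time |
|---|---|---|---|---|
| Thursday's | 0.050 M | 0.15 M | run made earlier |  |
| Tuesday's | 0.20 M | 0.15 M | run made earlier |  |
| flask | 0.10 M | 0.150 M |  | 10 min |

- Thursday's (time / min: target / %, starting material / %): 0.167: 13.6, 81.4; 0.417: 16.1, 62.3; 1.33: 8.0, 28.9; 4.00: 3.3, 7.7; 12.0: 2.5, 0.8
- Tuesday's (time / min: target / %, starting material / %): 0.167: 12.4, 84.6; 0.417: 12.0, 70.7; 1.33: 5.1, 54.2; 4.00: 3.1, 45.1; 12.0: 2.0, 41.5

(standard deviation of a reading: 0.5 percentage points)

1. time, not beyond 10 min, at which the flask holds most target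
2. the amount of target, in percent of the starting material charged, at that time
3. earliest time at which at least nineteen twentieths of that best amount are there, in min
4. latest time at which they still are, in min

- what may be going on: starting material + partner -> target; partner -> decomposed reagent; partner + target -> over-reaction product; target <-> isomer of the product

The one listed exit of the starting material leads to target, so its fall up to the second reading gives an apparent constant of making, averaged over that window: 1.13 /min on Thursday and 0.831 /min on Tuesday. Interpolated linearly in the charge, the flask gets 1.03 /min. Replacing the target curve by its mean between the first two readings, making minus net gain over mean target gives a loss constant of 4.47 /min and 4.69 /min, on average 4.58 /min.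

The making number, Θ, is the making constant over the loss constant, which is the target standing per unit of starting material when the two rates balance:

Θ = 0.226

peak = Θ^(1/(1−Θ)) = 14.6%

The same expression returns 15.9% for Thursday, against a reading of 16.1%, though that test shares its readings. The peak time needs a clock as well: ln(1/Θ) over the difference of the constants gives 0.420 min. My reckoning stands lower and later than the forecast of 15.4% at 0.32 min, above the mark from 0.21 min to 0.46 min: “The peak therefore comes early, where formation equals loss.”

The flask gives 15.1% at 0.348 min, above the mark from 0.239 min to 0.496 min.

    starting material + partner → target, rate k1*[starting material]*[partner]^1.5 (k = 0.380 /M^1.5/s)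
    partner → decomposed reagent (k = 0.00120 /s)
    partner + target → over-reaction product (k = 0.120 /M/s)
    target ⇌ isomer of the product (K = 20.0, k = 0.0540 /s)

At that time the flask holds target over starting material of 0.219, beside Θ. With 0.25 M of starting material, the extrapolated number gives 11.3%, and that neighbour flask reaches 12.2%. In the flask, the half-life of target by the forward step to its isomer, 0.21 min at 0.626 min, is far shorter than the 10 min allowed. At 10.0 min the flask holds 3.34% target and 65.7% isomer of the product.

The earlier runs and the new flask stem from a simulated flask on assumed constants, and the scatter is random.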